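**Plan**
1. Cuts, in order: the five acyl-level oxygen functions (four ArO–acyl groups, and CH2OH back to CO2Me) in one hydride step. Then the bridge bond CH2–C1′ (ring B), then the bond from the bridge CH2 to ring A (phenol Mannich reaction). Ring B goes back to 4,5-dibromocatechol and Br2.
2. Enabling feature in ring B: the carbon to be joined heads the contiguous row C1′–C2′(Br)–C3′(Br), and only C1′ has a C–H neighbour (C6′–H). In 3,4,5-tribromocatechol diacetate it therefore carries the only C–Br bond with a free ortho position. Pd(0) should insert there, and the two bromines left over are the 2′,3′-dibromide of the target.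
3. Enabling feature in ring A: the bridge CH2 stands ortho to one OH and para to the other. That is one of the two equivalent free positions of methyl 4-O-methylgallate, so CH2O/Me2NH places it without a regiochemical question. The neighbouring CO2Me is the later CH2OH.
4. The natural-polarity union (ring-A quinone methide plus dibromocatechol, Friedel–Crafts) is rejected. The free C–H of ring A, ortho/para to two OH groups, is a far better nucleophile than dibrominated ring B, so self-condensation should win. Instead the benzylic carbon is polarity-reversed (C–Cl to C–ZnCl) and two electrophilic carbons are united.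
5. Forward order: ring-A arm (steps 1–2), ring-B arm (steps 3–4), coupling (step 5), global hydride unmasking (step 6). No ring is formed.
6. Stereochemistry: none has to be set.

Key step: step 5

Assumption: the target has no stereocentre, stereoaxis or configured double bond. It is achiral, so the question of the enantiomer does not arise.

**Step 1**
Reactants: 1 methyl 3,5-dihydroxy-4-methoxybenzoate
Product: 2 methyl 2-[(dimethylamino)methyl]-3,5-dihydroxy-4-methoxybenzoate
Conditions: 37% aq. HCHO (1.0 equiv), 40% aq. Me2NH (1.05 equiv), EtOH, 0 °C → rt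
Reagents that add atoms: formaldehyde, C=O; dimethylamine, CNC
Why: Phenol Mannich reaction: the iminium ion attacks one of the two equivalent free ring positions of 1, each ortho to one OH and para to the other, so only one regioisomer is possible and one equivalent of reagent should hold the reaction at the mono-adduct.

**Step 2**
Reactants: 2 methyl 2-[(dimethylamino)methyl]-3,5-dihydroxy-4-methoxybenzoate
Product: 4 methyl 2-(chloromethyl)-3,5-bis[(ethoxycarbonyl)oxy]-4-methoxybenzoate, via methyl 2-[(dimethylamino)methyl]-3,5-bis[(ethoxycarbonyl)oxy]-4-methoxybenzoate 3 (not isolated)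
Conditions: ClCO2Et (4 equiv), iPr2NEt (2.2 equiv), CH2Cl2, 0 °C, then 40 °C
Reagents that add atoms: ethyl chloroformate, CCOC(=O)Cl
Why: Phenol O-acylation followed by von Braun-type acylative dealkylation: the N-acylammonium chloride collapses by attack of chloride on the benzylic carbon (benzyl is lost in preference to methyl), and the two electron-withdrawing carbonates keep the chloride from ionising to a quinone methide.

**Step 3**
Reactants: 5 4,5-dibromobenzene-1,2-diol (4,5-dibromocatechol)
Product: 6 3,4,5-tribromobenzene-1,2-diol
Conditions: Br2 (1.05 equiv), AcOH, rt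
Reagents that add atoms: bromine, BrBr
Why: Electrophilic aromatic bromination: 5 has two equivalent free positions, each ortho to an OH, and the third bromine deactivates the ring enough for one equivalent of Br2 to stop at the tribromide.

**Step 4**
Reactants: 6 3,4,5-tribromobenzene-1,2-diol
Product: 7 3,4,5-tribromo-1,2-phenylene diacetate
Conditions: Ac2O (3 equiv), pyridine (solvent), rt
Reagents that add atoms: acetic anhydride, CC(=O)OC(C)=O
Why: Standard O-acetylation, which removes the acidic, chelating catechol protons before the organozinc step, makes the ring more prone to oxidative addition and adds bulk next to C3–Br.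

**Step 5**
Reactants: 4 methyl 2-(chloromethyl)-3,5-bis[(ethoxycarbonyl)oxy]-4-methoxybenzoate; 7 3,4,5-tribromo-1,2-phenylene diacetate
Product: 9 methyl 2-[(4,5-diacetoxy-2,3-dibromophenyl)methyl]-3,5-bis[(ethoxycarbonyl)oxy]-4-methoxybenzoate, via {[2,4-bis(ethoxycarbonyloxy)-3-methoxy-6-(methoxycarbonyl)phenyl]methyl}zinc chloride 8 (not isolated)
Conditions: (i) 4, Zn dust (1.5 equiv), LiCl (1.5 equiv), THF, 25 °C, decant from Zn; (ii) 7 (1.2 equiv), Pd(PPh3)4 (3 mol %), THF, 25 → 50 °C
Reagents that add atoms: none
Why: LiCl-assisted insertion of zinc into the benzylic C–Cl bond of 4 reverses the polarity of the bridge carbon (benzylic zinc chlorides tolerate esters and carbonates), and a Negishi cycle follows: oxidative addition of Pd(0) to a C–Br bond of 7, transmetalation with 8 and reductive elimination to the CH2–C1′ bond. The closest known reaction type is the Pd-catalysed Negishi coupling of functionalised benzylic zinc chlorides with aryl bromides, together with the terminal-selective mono-coupling of 1,2,3-trihaloarenes. The step closes no ring and creates no stereocentre. It needs site selectivity among three C–Br bonds: only C5–Br of 7 has a hydrogen neighbour (C6–H), whereas C4–Br lies between two bromines and C3–Br between bromine and acetoxy, so the sterically sensitive Pd(PPh3)2 should insert at C5–Br. It must also stop after one coupling, which is secured because both C–Br bonds left in 9 are di-ortho-substituted and 7 is used in slight excess. Since no benzylic cation or quinone methide is involved and all four phenols are acylated, the nucleophilic C–H of ring A cannot interfere.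

**Step 6**
Reactants: 9 methyl 2-[(4,5-diacetoxy-2,3-dibromophenyl)methyl]-3,5-bis[(ethoxycarbonyl)oxy]-4-methoxybenzoate
Product: 10 3,4-dibromo-5-{[2,4-dihydroxy-6-(hydroxymethyl)-3-methoxyphenyl]methyl}benzene-1,2-diol (target)
Conditions: LiAlH4 (6 equiv), THF, 0 °C, Ar; cold aq. citric acid work-up
Reagents that add atoms: none
Why: Hydride reduction: LiAlH4 reduces the methyl ester to the hydroxymethyl group and cleaves the two aryl carbonates and the two aryl acetates by acyl attack in the same operation, while the aryl bromides, the aryl methyl ether and the diarylmethane should be inert at 0 °C.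

**Compound list**
1 | methyl 3,5-dihydroxy-4-methoxybenzoate | COC(=O)c1cc(O)c(OC)c(O)c1 | starting material
2 | methyl 2-[(dimethylamino)methyl]-3,5-dihydroxy-4-methoxybenzoate | COC(=O)c1cc(O)c(OC)c(O)c1CN(C)C | intermediate
3 | methyl 2-[(dimethylamino)methyl]-3,5-bis[(ethoxycarbonyl)oxy]-4-methoxybenzoate | COC(=O)c1cc(OC(=O)OCC)c(OC)c(OC(=O)OCC)c1CN(C)C | intermediate
4 | methyl 2-(chloromethyl)-3,5-bis[(ethoxycarbonyl)oxy]-4-methoxybenzoate | COC(=O)c1cc(OC(=O)OCC)c(OC)c(OC(=O)OCC)c1CCl | intermediate
5 | 4,5-dibromobenzene-1,2-diol | Oc1cc(Br)c(Br)cc1O | starting material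
6 | 3,4,5-tribromobenzene-1,2-diol | Oc1cc(Br)c(Br)c(Br)c1O | intermediate
7 | 3,4,5-tribromo-1,2-phenylene diacetate | CC(=O)Oc1cc(Br)c(Br)c(Br)c1OC(C)=O | intermediate
8 | {[2,4-bis(ethoxycarbonyloxy)-3-methoxy-6-(methoxycarbonyl)phenyl]methyl}zinc chloride | COC(=O)c1cc(OC(=O)OCC)c(OC)c(OC(=O)OCC)c1C[Zn]Cl | intermediate
9 | methyl 2-[(4,5-diacetoxy-2,3-dibromophenyl)methyl]-3,5-bis[(ethoxycarbonyl)oxy]-4-methoxybenzoate | COC(=O)c1cc(OC(=O)OCC)c(OC)c(OC(=O)OCC)c1Cc1cc(OC(C)=O)c(OC(C)=O)c(Br)c1Br | intermediate
10 | 3,4-dibromo-5-{[2,4-dihydroxy-6-(hydroxymethyl)-3-methoxyphenyl]methyl}benzene-1,2-diol | COc1c(O)cc(CO)c(Cc2cc(O)c(O)c(Br)c2Br)c1O | target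

Total step count: 6. Longest linear sequence: 4 (steps 1, 2, 5, 6).

**Steps most likely to fail**

**Step 5.** Pd(0) may not discriminate well enough between the three C–Br bonds, a second coupling may follow the first, or the zinc reagent may be lost by Wurtz-type homocoupling.
- The fallback secures selectivity by bond strength instead of by crowding. It sets out from zinc reagent 8 and comes back at 9.
- The partner is built from purchased 2,3-dibromophenol F1. Magnesium-mediated ortho-formylation (MgCl2, Et3N, paraformaldehyde, MeCN, reflux) should give 3,4-dibromo-2-hydroxybenzaldehyde F2.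
- Iodination (NIS, cat. TFA, MeCN) goes para to OH and meta to CHO, the one position both groups favour, to give 3,4-dibromo-2-hydroxy-5-iodobenzaldehyde F3.
- Dakin oxidation (H2O2, aq. NaOH) should give 3,4-dibromo-5-iodobenzene-1,2-diol F4, and Ac2O/pyridine then gives 3,4-dibromo-5-iodo-1,2-phenylene diacetate F5.
- Negishi coupling of 8 with F5 at room temperature should take place at the C–I bond only and give 9.

**Step 2.** At the crowded, di-ortho-substituted benzylic carbon the acylammonium salt may lose N-methyl instead of benzyl, or the C–N cleavage may stay incomplete.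
- The fallback exchanges the amine by the elimination–addition reaction of phenolic Mannich bases instead of by displacement. It sets out from 2 and comes back at 10.
- Refluxing Ac2O should replace NMe2 by OAc and acetylate both phenols, giving methyl 3,5-diacetoxy-2-(acetoxymethyl)-4-methoxybenzoate F6.
- HBr in AcOH at rt should give methyl 3,5-diacetoxy-2-(bromomethyl)-4-methoxybenzoate F7.
- Zn/LiCl in THF then gives {[2,4-diacetoxy-3-methoxy-6-(methoxycarbonyl)phenyl]methyl}zinc bromide F8.
- Negishi coupling of F8 with 7 as in step 5 gives methyl 3,5-diacetoxy-2-[(4,5-diacetoxy-2,3-dibromophenyl)methyl]-4-methoxybenzoate F9.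
- LiAlH4 as in step 6 gives 10.

**Step 1.** Aminomethylation may run on to the second equivalent ring position, because the first substituent hardly deactivates the ring.
- The fallback uses a self-limiting electrophile. It sets out from 1 and comes back at 2.
- Rieche formylation (Cl2CHOMe, TiCl4, CH2Cl2, 0 °C) should stop at methyl 2-formyl-3,5-dihydroxy-4-methoxybenzoate F10, since the formyl group deactivates the ring.
- Reductive amination (Me2NH·HCl, NaBH(OAc)3, 1,2-dichloroethane, rt) then gives 2.

**Further compounds**
F1 | step 5 | 2,3-dibromophenol | Oc1cccc(Br)c1Br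
F2 | step 5 | 3,4-dibromo-2-hydroxybenzaldehyde | O=Cc1ccc(Br)c(Br)c1O
F3 | step 5 | 3,4-dibromo-2-hydroxy-5-iodobenzaldehyde | O=Cc1cc(I)c(Br)c(Br)c1O
F4 | step 5 | 3,4-dibromo-5-iodobenzene-1,2-diol | Oc1cc(I)c(Br)c(Br)c1O
F5 | step 5 | 3,4-dibromo-5-iodo-1,2-phenylene diacetate | CC(=O)Oc1cc(I)c(Br)c(Br)c1OC(C)=O
F6 | step 2 | methyl 3,5-diacetoxy-2-(acetoxymethyl)-4-methoxybenzoate | COC(=O)c1cc(OC(C)=O)c(OC)c(OC(C)=O)c1COC(C)=O
F7 | step 2 | methyl 3,5-diacetoxy-2-(bromomethyl)-4-methoxybenzoate | COC(=O)c1cc(OC(C)=O)c(OC)c(OC(C)=O)c1CBr
F8 | step 2 | {[2,4-diacetoxy-3-methoxy-6-(methoxycarbonyl)phenyl]methyl}zinc bromide | COC(=O)c1cc(OC(C)=O)c(OC)c(OC(C)=O)c1C[Zn]Br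
F9 | step 2 | methyl 3,5-diacetoxy-2-[(4,5-diacetoxy-2,3-dibromophenyl)methyl]-4-methoxybenzoate | COC(=O)c1cc(OC(C)=O)c(OC)c(OC(C)=O)c1Cc1cc(OC(C)=O)c(OC(C)=O)c(Br)c1Br
F10 | step 1 | methyl 2-formyl-3,5-dihydroxy-4-methoxybenzoate | COC(=O)c1cc(O)c(OC)c(O)c1C=O
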